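## Analysis of the target

The target is a (2S)-flavanone. Flavanone numbering is used throughout: O1, C2, C3, C4, C4a, C5–C8, C8a for rings C and A, and C1'–C6' for ring B. Ring A carries free hydroxyls at C5 and C7 and a 3-hydroxy-3-methylbutyl chain at C8. Ring B carries a free 2'-hydroxyl and a 2,2-dimethyl-2H-pyran fused linearly across C4'–C5', so the C2 substituent is a 7-hydroxy-2,2-dimethyl-2H-chromen-6-yl group. The only stereocentre is C2; it is benzylic, bonded to O1 and β to the C4 carbonyl. That position makes it fragile. Base opens ring C by retro-oxa-Michael reaction through the C3 enolate, and acid can ionise C2–O1 because the 2'- and 4'-oxygens stabilise the benzylic cation. Acid would also close the tertiary alcohol onto the neighbouring 7-hydroxyl to give a dimethylchroman and can add to the chromene alkene. The difficulties are therefore three: setting C2 without relying on the reversible oxa-Michael closure, fixing the regiochemistry of ring A (C8, not C6) and of the pyran fusion (linear, not angular), and finishing without strong acid or base. The strategy rests on reading C3–C4 of ring C as the C3=C4 double bond of a 4-silyloxy-2H-chromene. Ring C can then be closed by alkene metathesis between a vinyl group on C2 and a 1-silyloxyvinyl group on C4a, and C2 is an ordinary allylic aryl ether carbon that is set by a catalyst before ring C exists.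

## Retrosynthetic reasoning

**20 back to 19.** All five O–Si bonds of 19 are cut in one operation: three aryl silyl ethers, the tertiary silyl ether and the silyl enol ether, which returns the C4 ketone. Every hydroxyl is carried as a silyl ether for this reason. The last step then needs only buffered fluoride, with no acid that would cyclise the side chain onto O7 or ionise C2–O1 and no free base that would open ring C. The forward reaction has to protonate C3 faster than a transient enolate can expel O1.

**19 back to 18.** The C3=C4 double bond is cut. It is the only carbon–carbon bond of ring C whose metathesis disconnection leaves C2 saturated. Cutting C2–C3 instead would put C2 into an alkene and erase the stereocentre, and cutting O1–C2 last would bring back the oxa-Michael closure. What is gained is a ring closure that forms no stereocentre and never exposes C2 to a carbonyl β-position. The forward reaction has to engage a hindered, electron-rich 1,1-disubstituted alkene and leave the new double bond where it forms.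

**18 back to 17.** The enol O–Si bond is cut, which returns the methyl ketone. The acetyl methyl carbon is a throwaway carbon that leaves in the metathesis. The forward reaction has to silylate the ketone oxygen without ionising the neighbouring benzylic, allylic aryl ether.

**17 back to 7 and 16.** The O1–C2 bond is cut between the phenol oxygen of 7 and the allylic carbon of 16. This is the one bond whose formation can be made enantioselective by a reagent-controlled, branched-selective allylic substitution. The forward reaction has to deliver a hindered, ketone-chelated aryloxide to the aryl-bearing allyl terminus on one face and stop there.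

**7 back to 3 and 5 (through 6).** The bond between C8 and the first chain carbon is cut. An sp2–sp3 cross-coupling places the chain exactly where the halogen sits and brings the tertiary oxygen in already protected. The forward reaction has to couple at a doubly flanked position next to a free phenol.

**3 back to 2 and then 1.** The C–I bond and two aryl O–Si bonds are cut. Compound 1 is symmetric, so bis-silylation leaves one chelated hydroxyl, and this hydroxyl later becomes O1. Iodination ortho to it defines C8; the alternative position lies between two bulky silyloxy groups.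

**5 back to 4.** The O–Si bond is cut; the tertiary alcohol is masked before hydroboration.

**16 back to 15, 14 and 13.** The carbonate C–O bond, the ester oxidation level and the aryl–alkene bond are cut in turn. A Heck reaction on the aryl bromide supplies the (E)-configured three-carbon arm that the allylic substitution requires.

**13 back to 11 (through 12), 10, and 8 with 9.** The chromene alkene comes from the chromanone by reduction and dehydration. The chromanone comes from acylation of 8 by 9 followed by ring closure. The bromine of 8 blocks the position that would otherwise lead to mixtures, dictates linear fusion, and then serves as the coupling handle.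

## Alternatives that were turned down

**Alternative 1:** Ring A is disconnected entirely, the last bond formed being C4a–C5, and ring C is present from the start as a 2-aryl-2,3-dihydropyran-4-one. In the forward key step the dioxinone A2 is heated and loses its ketal carbon to give the acylketene A3. Its enol form, enolised toward C8, closes C4a–C5 by 6π-electrocyclisation and tautomerises to the resorcinol A1.
- For it: the oxygen pattern of ring A and the position of the C8 chain follow from construction, so no aromatic substitution has to be regioselective. The two phenols emerge unprotected. C2 could be set very early by an established asymmetric hetero-Diels–Alder reaction.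
- Against it: A2 needs a branched carbon bearing both the dioxinone and the side chain on the fully substituted enol-ether carbon of the dihydropyranone. Building that is a long linear sequence of enolate chemistry on a ring that opens by β-elimination of its own ring oxygen. The thermolysis runs above 100 °C on a substrate whose C2–O bond is activated by an electron-rich aryl group, so C2 is at risk in the key step itself. The enolisation must also go toward C8 and not elsewhere.
- Comparison: this alternative is stronger on ring A regiochemistry and on protecting-group economy. The chosen route reaches the same ring A pattern in three operations from symmetric 1, with one iodination carrying the regiochemical burden, and its precursor 18 is far shorter to make than A2.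

**Alternative 2:** C3–C4 and O1–C2 are disconnected together. In the forward key step a chiral phosphoric acid removes one methoxy group from the acetal A5 to give the ortho-quinone methide A7, and the hydroxystyrene A6 adds across it to close ring C as the 4-methoxyflavan A4.
- For it: it is the most convergent plan, forming two bonds, the ring and the stereocentre in one catalytic step from two short fragments, and it tolerates the free tertiary alcohol.
- Against it: A6 has two electron-rich styrene-type alkenes, the vinyl group and the chromene double bond. Both can act as the 2π partner and both oligomerise under acid. A7 is stabilised by two alkoxy groups and flanked by the side chain, so it is a sluggish electrophile and an uncatalysed racemic pathway can compete. A4 is at the wrong oxidation level at C4: the methyl ether must be hydrolysed and oxidised next to a chromene, a free phenol and electron-rich rings, and the methoxymethyl groups then need acid that endangers the tertiary alcohol and C2. The acid catalyst can also reopen C2–O1 of A4, which carries a doubly oxygen-activated aryl group.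
- Comparison: this alternative is stronger on convergence. The chosen strategy offers C4 at the ketone level from the moment ring C forms, and an endgame that is one fluoride treatment.

**Alternative 3:** The C5'–C4'' bond of the pyran on ring B is disconnected, leaving the tertiary propargyl ether A9. In the forward key step a cationic monovalent gold catalyst activates the alkyne and C5' attacks it in 6-endo fashion to give A8.
- For it: ring B is a simple resorcinol-type ring through most of the synthesis, the acid- and oxidant-sensitive chromene alkene appears only at the end, and the reaction type is mild and known for aryl propargyl ethers.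
- Against it: it does not address how ring C and C2 of A9 are made, so the central problem is left to another asymmetric flavanone synthesis. The closure can go to C3', which lies between two oxygens and is electronically the better nucleophile, so linear fusion depends only on the bulk of the 2'-silyl group. A Lewis-acidic metal acts on a flavanone whose C2–O1 bond is activated by the 2'- and 4'-oxygens, and the tertiary propargylic ether can itself ionise. A regiochemical error would fall on the most advanced intermediate, and the methoxymethyl groups still need acid afterwards.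
- Comparison: this alternative is stronger in keeping the chromene out of the route and in having a shorter ring B fragment. The chosen strategy fixes linear fusion at the outset through the bromine of 8 and deals with the stereocentre directly.

Key step: step 13

## Route

Assumption: the cyclometalated iridium catalyst from the (Sa,Sc,Sc) phosphoramidite is taken to send the aryloxide to the Si face of the aryl-bearing allyl terminus, which gives the S ether. If the facial sense on this substrate is the opposite, the mirror-image ligand is used and nothing else changes.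

Step 1
Reactants: 1 2',4',6'-trihydroxyacetophenone
Product: 2 1-[2-hydroxy-4,6-bis(triisopropylsilyloxy)phenyl]ethan-1-one
Conditions: TIPSCl (2.2 equiv), imidazole, DMF, 0 °C → rt
Reagents that add atoms: triisopropylsilyl chloride, CC(C)[Si](Cl)(C(C)C)C(C)C
Why: Silyl ether formation; the para hydroxyl and one ortho hydroxyl react, while the last ortho hydroxyl is hydrogen-bonded to the ketone and flanked, so the bulky chloride should stop at the bis-ether.

Step 2
Reactants: 2 1-[2-hydroxy-4,6-bis(triisopropylsilyloxy)phenyl]ethan-1-one
Product: 3 1-[2-hydroxy-3-iodo-4,6-bis(triisopropylsilyloxy)phenyl]ethan-1-one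
Conditions: NIS (1.05 equiv), DMF, 0 °C → rt, dark
Reagents that add atoms: N-iodosuccinimide, O=C1CCC(=O)N1I
Why: Electrophilic aromatic iodination of a phenol; the position ortho to the free hydroxyl is activated and accessible, whereas the only other free position lies between two triisopropylsilyloxy groups and is shielded.

Step 3
Reactants: 4 2-methylbut-3-en-2-ol
Product: 5 triethyl[(2-methylbut-3-en-2-yl)oxy]silane
Conditions: TESOTf, 2,6-lutidine, CH2Cl2, 0 °C
Reagents that add atoms: triethylsilyl trifluoromethanesulfonate, CC[Si](CC)(CC)OS(=O)(=O)C(F)(F)F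
Why: Silylation of a tertiary alcohol with a silyl triflate; the tertiary triethylsilyl ether tolerates borane, base and palladium and is removed by fluoride at the end.

Step 4
Reactants: 5 triethyl[(2-methylbut-3-en-2-yl)oxy]silane; 3 1-[2-hydroxy-3-iodo-4,6-bis(triisopropylsilyloxy)phenyl]ethan-1-one
Product: 7 1-{2-hydroxy-3-[3-methyl-3-(triethylsilyloxy)butyl]-4,6-bis(triisopropylsilyloxy)phenyl}ethan-1-one, via B-alkyl-9-BBN adduct 6 (not isolated)
Conditions: 9-BBN-H, THF, rt; then 3, Pd(OAc)2 (5 mol%), SPhos (10 mol%), K3PO4 (3 M aq), THF, 60 °C
Reagents that add atoms: 9-borabicyclo[3.3.1]nonane, B1C2CCCC1CCC2 (its boron is carried in intermediate 6 only; 7 keeps nothing but hydrogen from it)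
Why: Anti-Markovnikov hydroboration of the terminal alkene, then B-alkyl Suzuki–Miyaura coupling; a bulky biaryl phosphine is chosen for the doubly flanked, electron-rich iodide, and under base the substrate is a phenoxide, which makes its aryl silyl ethers poor leaving groups.

Step 5
Reactants: 8 4-bromobenzene-1,3-diol; 9 3-methylbut-2-enoic acid
Product: 10 6-bromo-7-hydroxy-2,2-dimethylchroman-4-one
Conditions: MeSO3H/P2O5 (10:1 w/w), 70 °C
Reagents that add atoms: none
Why: Friedel–Crafts acylation at the carbon para to one hydroxyl and ortho to the other (the second such carbon carries bromine), followed by oxa-Michael closure of the ortho hydroxyl onto the enone; the bromine thereby enforces linear fusion.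

Step 6
Reactants: 10 6-bromo-7-hydroxy-2,2-dimethylchroman-4-one
Product: 11 6-bromo-2,2-dimethyl-7-(triisopropylsilyloxy)chroman-4-one
Conditions: TIPSCl, imidazole, DMF, rt
Reagents that add atoms: triisopropylsilyl chloride, CC(C)[Si](Cl)(C(C)C)C(C)C
Why: Silylation of an acidic phenol; triisopropylsilyl is chosen because it should survive borohydride in methanol, the amine base of the Heck step and the aluminium hydride, yet leave with fluoride.

Step 7
Reactants: 11 6-bromo-2,2-dimethyl-7-(triisopropylsilyloxy)chroman-4-one
Product: 13 [(6-bromo-2,2-dimethyl-2H-chromen-7-yl)oxy]triisopropylsilane, via chroman-4-ol 12 (not isolated)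
Conditions: NaBH4, MeOH/THF, 0 °C; then TsOH·H2O (2 mol%), toluene, 60 °C
Reagents that add atoms: none
Why: Borohydride reduction of the aryl ketone, then acid-catalysed E1 dehydration; the benzylic cation is stabilised by the para silyloxy group and the ortho ring oxygen, so a trace of acid should suffice and the aryl silyl ether should stay on.

Step 8
Reactants: 13 [(6-bromo-2,2-dimethyl-2H-chromen-7-yl)oxy]triisopropylsilane
Product: 14 methyl (E)-3-[2,2-dimethyl-7-(triisopropylsilyloxy)-2H-chromen-6-yl]prop-2-enoate
Conditions: methyl acrylate, Pd2(dba)3 (2.5 mol%), [HP(t-Bu)3]BF4 (10 mol%), Cy2NMe, 1,4-dioxane, 80 °C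
Reagents that add atoms: methyl acrylate, C=CC(=O)OC
Why: Mizoroki–Heck coupling; the electron-rich trialkylphosphine allows oxidative addition of the electron-rich, ortho-substituted bromide, syn insertion and syn β-hydride elimination give the E alkene, and the internal chromene alkene next to a quaternary carbon should not compete with the acrylate.

Step 9
Reactants: 14 methyl (E)-3-[2,2-dimethyl-7-(triisopropylsilyloxy)-2H-chromen-6-yl]prop-2-enoate
Product: 15 (E)-3-[2,2-dimethyl-7-(triisopropylsilyloxy)-2H-chromen-6-yl]prop-2-en-1-ol
Conditions: i-Bu2AlH (2.3 equiv), CH2Cl2, −78 °C; aq. sodium potassium tartrate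
Reagents that add atoms: none
Why: 1,2-Reduction of an unsaturated ester to the allylic alcohol by an aluminium hydride; the alkene geometry and the aryl silyl ether are not touched.

Step 10
Reactants: 15 (E)-3-[2,2-dimethyl-7-(triisopropylsilyloxy)-2H-chromen-6-yl]prop-2-en-1-ol
Product: 16 (E)-3-[2,2-dimethyl-7-(triisopropylsilyloxy)-2H-chromen-6-yl]prop-2-en-1-yl methyl carbonate
Conditions: ClCO2Me, pyridine, CH2Cl2, 0 °C
Reagents that add atoms: methyl chloroformate, COC(=O)Cl
Why: Acylation of a primary alcohol to the methyl carbonate, the standard leaving group for iridium-catalysed allylic substitution; it also releases the methoxide that deprotonates the phenol in the next step.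

Step 11
Reactants: 7 1-{2-hydroxy-3-[3-methyl-3-(triethylsilyloxy)butyl]-4,6-bis(triisopropylsilyloxy)phenyl}ethan-1-one; 16 (E)-3-[2,2-dimethyl-7-(triisopropylsilyloxy)-2H-chromen-6-yl]prop-2-en-1-yl methyl carbonate
Product: 17 1-{2-{[(1S)-1-[2,2-dimethyl-7-(triisopropylsilyloxy)-2H-chromen-6-yl]prop-2-en-1-yl]oxy}-3-[3-methyl-3-(triethylsilyloxy)butyl]-4,6-bis(triisopropylsilyloxy)phenyl}ethan-1-one
Conditions: [Ir(cod)Cl]2 (2 mol%), (Sa,Sc,Sc)-O,O'-(1,1'-binaphthyl-2,2'-diyl) N,N-bis[1-(2-methoxyphenyl)ethyl]phosphoramidite (4 mol%), pre-activated with n-PrNH2; 16 (1.3 equiv), THF, 35 °C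
Reagents that add atoms: none
Why: Iridium-catalysed asymmetric allylic etherification of a phenol: ionisation of the carbonate gives an allyliridium cation, the released methoxide deprotonates the phenol, and the aryloxide attacks the aryl-substituted terminus anti to the metal, which gives the branched ether. The chiral cyclometalated phosphoramidite controls the face and so sets C2 as S; the ligand with 2-methoxyphenyl arms is chosen because ortho-oxygenated cinnamyl electrophiles need it. C-Allylation at the one free ring A carbon is blocked by its two flanking silyloxy groups, and a Claisen shift is blocked because both ortho positions are substituted.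

Step 12
Reactants: 17 1-{2-{[(1S)-1-[2,2-dimethyl-7-(triisopropylsilyloxy)-2H-chromen-6-yl]prop-2-en-1-yl]oxy}-3-[3-methyl-3-(triethylsilyloxy)butyl]-4,6-bis(triisopropylsilyloxy)phenyl}ethan-1-one
Product: 18 tert-butyl{[1-(2-{[(1S)-1-[2,2-dimethyl-7-(triisopropylsilyloxy)-2H-chromen-6-yl]prop-2-en-1-yl]oxy}-3-[3-methyl-3-(triethylsilyloxy)butyl]-4,6-bis(triisopropylsilyloxy)phenyl)ethenyl]oxy}dimethylsilane
Conditions: TBSOTf (1.3 equiv), Et3N (3 equiv), CH2Cl2, −78 → 0 °C
Reagents that add atoms: tert-butyldimethylsilyl trifluoromethanesulfonate, CC(C)(C)[Si](C)(C)OS(=O)(=O)C(F)(F)F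
Why: Soft enolisation of a methyl ketone: the carbonyl oxygen, the most basic site, is silylated and the amine removes a methyl proton, so no free enolate forms that could take a silyl group from the neighbouring aryl ether or deprotonate C2. Excess amine and low temperature should keep the silyl triflate from ionising the hindered, weakly basic ether oxygen at C2.

Step 13
Reactants: 18 tert-butyl{[1-(2-{[(1S)-1-[2,2-dimethyl-7-(triisopropylsilyloxy)-2H-chromen-6-yl]prop-2-en-1-yl]oxy}-3-[3-methyl-3-(triethylsilyloxy)butyl]-4,6-bis(triisopropylsilyloxy)phenyl)ethenyl]oxy}dimethylsilane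
Product: 19 (2S)-4-(tert-butyldimethylsilyloxy)-2-[2,2-dimethyl-7-(triisopropylsilyloxy)-2H-chromen-6-yl]-8-[3-methyl-3-(triethylsilyloxy)butyl]-5,7-bis(triisopropylsilyloxy)-2H-chromene
Conditions: RuCl2(=CHPh)(H2IMes)(PCy3) (second-generation Grubbs catalyst, 10 mol%), 1,4-benzoquinone (20 mol%), toluene (5 mM), 50 °C, argon sparge, dark
Reagents that add atoms: none
Why: This is ring-closing metathesis of a silyl enol ether with a terminal alkene, the oxygen counterpart of the known closure of N-allyl ortho-(1-silyloxyvinyl)anilines to 4-silyloxy-1,2-dihydroquinolines and of the known metathesis route to 2H-chromenes. The ruthenium benzylidene exchanges onto the monosubstituted C2 vinyl group to give an alkylidene at C3; [2+2] cycloaddition with the 1-silyloxyvinyl group on C4a and cycloreversion of the ruthenacyclobutane then form C3=C4 and release ethylene, the two lost carbons being the vinyl terminus and the former acetyl methyl. Ring C closes as a six-membered ring through this metallacycle, with the two reacting carbons held ortho to each other on ring A and the closure driven by loss of ethylene. No stereocentre is formed and no bond to C2 takes part, so the S configuration set in step 11 is carried through. Site selectivity among the three alkenes comes from the substrate: the silyloxyalkene is 1,1-disubstituted and cannot be attacked first, and the chromene alkene is cis-disubstituted, conjugated and next to a quaternary carbon, so opening it is slow and reversible. The double bond must also stay at C3=C4: benzoquinone removes ruthenium hydrides that would move it to C2=C3 or turn the vinyl group into an enol ether, and moderate temperature with exclusion of light guards against racemisation of the 2H-chromene by electrocyclic ring opening.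

Step 14
Reactants: 19 (2S)-4-(tert-butyldimethylsilyloxy)-2-[2,2-dimethyl-7-(triisopropylsilyloxy)-2H-chromen-6-yl]-8-[3-methyl-3-(triethylsilyloxy)butyl]-5,7-bis(triisopropylsilyloxy)-2H-chromene
Product: 20 (2S)-5,7-dihydroxy-2-(7-hydroxy-2,2-dimethyl-2H-chromen-6-yl)-8-(3-hydroxy-3-methylbutyl)chroman-4-one
Conditions: TBAF/AcOH (1:1, 8 equiv), THF, 0 °C → rt
Reagents that add atoms: none
Why: Fluoride-mediated cleavage of all O–Si bonds; the enol ether gives the C4 ketone by protonation at C3, which creates no stereocentre. Acetic acid protonates the enolate and the phenoxides as they form, so retro-oxa-Michael opening of ring C should not compete, and no strong acid is present to ionise C2–O1 or to cyclise the tertiary alcohol onto O7.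

## Compound list

1 | 2',4',6'-trihydroxyacetophenone | CC(=O)c1c(O)cc(O)cc1O | starting material
2 | 1-[2-hydroxy-4,6-bis(triisopropylsilyloxy)phenyl]ethan-1-one | CC(=O)c1c(O)cc(O[Si](C(C)C)(C(C)C)C(C)C)cc1O[Si](C(C)C)(C(C)C)C(C)C | intermediate
3 | 1-[2-hydroxy-3-iodo-4,6-bis(triisopropylsilyloxy)phenyl]ethan-1-one | CC(=O)c1c(O)c(I)c(O[Si](C(C)C)(C(C)C)C(C)C)cc1O[Si](C(C)C)(C(C)C)C(C)C | intermediate
4 | 2-methylbut-3-en-2-ol | CC(C)(O)C=C | starting material
5 | triethyl[(2-methylbut-3-en-2-yl)oxy]silane | CC[Si](CC)(CC)OC(C)(C)C=C | intermediate
6 | 9-[3-methyl-3-(triethylsilyloxy)butyl]-9-borabicyclo[3.3.1]nonane | CC[Si](CC)(CC)OC(C)(C)CCB1C2CCCC1CCC2 | intermediate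
7 | 1-{2-hydroxy-3-[3-methyl-3-(triethylsilyloxy)butyl]-4,6-bis(triisopropylsilyloxy)phenyl}ethan-1-one | CC(=O)c1c(O)c(CCC(C)(C)O[Si](CC)(CC)CC)c(O[Si](C(C)C)(C(C)C)C(C)C)cc1O[Si](C(C)C)(C(C)C)C(C)C | intermediate
8 | 4-bromobenzene-1,3-diol | Oc1ccc(Br)c(O)c1 | starting material
9 | 3-methylbut-2-enoic acid | CC(C)=CC(=O)O | starting material
10 | 6-bromo-7-hydroxy-2,2-dimethylchroman-4-one | CC1(C)CC(=O)c2cc(Br)c(O)cc2O1 | intermediate
11 | 6-bromo-2,2-dimethyl-7-(triisopropylsilyloxy)chroman-4-one | CC1(C)CC(=O)c2cc(Br)c(O[Si](C(C)C)(C(C)C)C(C)C)cc2O1 | intermediate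
12 | 6-bromo-2,2-dimethyl-7-(triisopropylsilyloxy)chroman-4-ol (racemic) | CC1(C)CC(O)c2cc(Br)c(O[Si](C(C)C)(C(C)C)C(C)C)cc2O1 | intermediate
13 | [(6-bromo-2,2-dimethyl-2H-chromen-7-yl)oxy]triisopropylsilane | CC1(C)C=Cc2cc(Br)c(O[Si](C(C)C)(C(C)C)C(C)C)cc2O1 | intermediate
14 | methyl (E)-3-[2,2-dimethyl-7-(triisopropylsilyloxy)-2H-chromen-6-yl]prop-2-enoate | COC(=O)/C=C/c1cc2c(cc1O[Si](C(C)C)(C(C)C)C(C)C)OC(C)(C)C=C2 | intermediate
15 | (E)-3-[2,2-dimethyl-7-(triisopropylsilyloxy)-2H-chromen-6-yl]prop-2-en-1-ol | OC/C=C/c1cc2c(cc1O[Si](C(C)C)(C(C)C)C(C)C)OC(C)(C)C=C2 | intermediate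
16 | (E)-3-[2,2-dimethyl-7-(triisopropylsilyloxy)-2H-chromen-6-yl]prop-2-en-1-yl methyl carbonate | COC(=O)OC/C=C/c1cc2c(cc1O[Si](C(C)C)(C(C)C)C(C)C)OC(C)(C)C=C2 | intermediate
17 | 1-{2-{[(1S)-1-[2,2-dimethyl-7-(triisopropylsilyloxy)-2H-chromen-6-yl]prop-2-en-1-yl]oxy}-3-[3-methyl-3-(triethylsilyloxy)butyl]-4,6-bis(triisopropylsilyloxy)phenyl}ethan-1-one | CC(C)(O[Si](CC)(CC)CC)CCc1c(O[Si](C(C)C)(C(C)C)C(C)C)cc(O[Si](C(C)C)(C(C)C)C(C)C)c(C(C)=O)c1O[C@H](c1cc2c(cc1O[Si](C(C)C)(C(C)C)C(C)C)OC(C)(C)C=C2)C=C | intermediate
18 | tert-butyl{[1-(2-{[(1S)-1-[2,2-dimethyl-7-(triisopropylsilyloxy)-2H-chromen-6-yl]prop-2-en-1-yl]oxy}-3-[3-methyl-3-(triethylsilyloxy)butyl]-4,6-bis(triisopropylsilyloxy)phenyl)ethenyl]oxy}dimethylsilane | CC(C)(O[Si](CC)(CC)CC)CCc1c(O[Si](C(C)C)(C(C)C)C(C)C)cc(O[Si](C(C)C)(C(C)C)C(C)C)c(C(=C)O[Si](C)(C)C(C)(C)C)c1O[C@H](c1cc2c(cc1O[Si](C(C)C)(C(C)C)C(C)C)OC(C)(C)C=C2)C=C | intermediate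
19 | (2S)-4-(tert-butyldimethylsilyloxy)-2-[2,2-dimethyl-7-(triisopropylsilyloxy)-2H-chromen-6-yl]-8-[3-methyl-3-(triethylsilyloxy)butyl]-5,7-bis(triisopropylsilyloxy)-2H-chromene | CC(C)(O[Si](CC)(CC)CC)CCc1c(O[Si](C(C)C)(C(C)C)C(C)C)cc(O[Si](C(C)C)(C(C)C)C(C)C)c2c1O[C@H](c1cc3c(cc1O[Si](C(C)C)(C(C)C)C(C)C)OC(C)(C)C=C3)C=C2O[Si](C)(C)C(C)(C)C | intermediate
20 | (2S)-5,7-dihydroxy-2-(7-hydroxy-2,2-dimethyl-2H-chromen-6-yl)-8-(3-hydroxy-3-methylbutyl)chroman-4-one | CC(C)(O)CCc1c(O)cc(O)c2c1O[C@H](c1cc3c(cc1O)OC(C)(C)C=C3)CC2=O | target

## Step count and least certain steps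

Total step count: 14. Longest linear sequence: 10 steps (steps 5 to 10, then 11 to 14). The ring A branch (steps 1, 2 and 4) and the side-chain step 3 join at steps 4 and 11.

**Step 13 (key step).** Three things may go wrong.
- The closure may be slow or fail. The 1,1-disubstituted silyloxyalkene is flanked by the C5 silyloxy group, the alkylidene sits on a crowded carbon, and the catalyst can be diverted into an unreactive heteroatom-stabilised carbene.
- The double bond may migrate through ruthenium hydrides, either in the product toward C2=C3 or in the vinyl group before closure. Either would erase C2.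
- The 2H-chromene may lose its configuration by reversible electrocyclic ring opening under heat or light.

The fallback gives up metathesis and creates C2 by conjugate addition; it sets out from 7 and from 13 and rejoins the route at 20. Heating 7 with N,N-dimethylformamide dimethyl acetal should give the enaminone (E)-3-(dimethylamino)-1-{2-hydroxy-3-[3-methyl-3-(triethylsilyloxy)butyl]-4,6-bis(triisopropylsilyloxy)phenyl}prop-2-en-1-one F1. With pyridinium tosylate in warm toluene F1 should close onto the free phenol, with loss of dimethylamine, to the chromone 8-[3-methyl-3-(triethylsilyloxy)butyl]-5,7-bis(triisopropylsilyloxy)-4H-chromen-4-one F2. Bromine–lithium exchange on 13 (n-BuLi, THF, −78 °C), B(Oi-Pr)3 and mild hydrolysis should give [2,2-dimethyl-7-(triisopropylsilyloxy)-2H-chromen-6-yl]boronic acid F3. Rhodium-catalysed asymmetric 1,4-addition of F3 to F2 ([Rh(OH)(cod)]2 with the antipode of a chiral diene or bisphosphine ligand that gives 2S, aqueous dioxane) is known chemistry for making flavanones from chromones. It should give the protected flavanone (2S)-2-[2,2-dimethyl-7-(triisopropylsilyloxy)-2H-chromen-6-yl]-8-[3-methyl-3-(triethylsilyloxy)butyl]-5,7-bis(triisopropylsilyloxy)chroman-4-one F4, which the conditions of step 14 convert into 20.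

**Step 11.** Four things may go wrong.
- The phenol is chelated to the ketone and flanked on both sides, so attack on the allyliridium cation may be slow.
- The ortho silyloxy group on the electrophile may lower rate and facial selectivity.
- The product, an ether of an acidic phenol with an electron-rich 1-arylallyl group, may re-ionise on the catalyst. That erodes the enantiomeric purity and leaks to the linear ether.
- The sense of induction rests on the assumption stated before the steps.

The fallback makes the same bond within a pre-formed ion pair; it sets out from 15 and 7 and rejoins at 17. Alcohol 15 with 1,1'-carbonyldiimidazole should give (E)-3-[2,2-dimethyl-7-(triisopropylsilyloxy)-2H-chromen-6-yl]prop-2-en-1-yl 1H-imidazole-1-carboxylate F5. F5 should acylate the sodium phenoxide of 7 to give the mixed carbonate 2-acetyl-6-[3-methyl-3-(triethylsilyloxy)butyl]-3,5-bis(triisopropylsilyloxy)phenyl (E)-3-[2,2-dimethyl-7-(triisopropylsilyloxy)-2H-chromen-6-yl]prop-2-en-1-yl carbonate F6. The same iridium–phosphoramidite catalyst then effects the known decarboxylative allylic etherification of aryl allyl carbonates. The aryloxide is released only as the counter-ion of the allyliridium cation, free of alkali metal chelation and of competing methoxide, and 17 should result.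

**Step 12.** The silyl triflate may ionise the benzylic, allylic C2–O bond, which is activated by the 2'- and 4'-oxygens, and that would racemise or cleave the ether. The fallback replaces electrophilic activation of the carbonyl by enolate chemistry and runs from 17 directly to 18. KN(SiMe3)2 in THF at −78 °C with TBSCl present removes a methyl proton kinetically and the potassium enolate is trapped on oxygen as it forms. No Lewis acid is present and no new compound arises (F0).

**Step 14.** Fluoride may generate the C3 enolate or ring A phenoxides faster than the buffer protonates them, which would open ring C and epimerise C2. The tertiary triethylsilyl ether may also lag behind the aryl ethers. The fallback separates the two mechanisms and runs from 19 to 20 in two stages. HF·pyridine buffered with pyridine in THF at 0 °C should protonate the enol ether at C3 (no enolate is involved) and remove the triethylsilyl group. This should give (2S)-2-[2,2-dimethyl-7-(triisopropylsilyloxy)-2H-chromen-6-yl]-8-(3-hydroxy-3-methylbutyl)-5,7-bis(triisopropylsilyloxy)chroman-4-one F7. Its three aryl silyl ethers are then cleaved with TBAF/AcOH at 0 °C, conditions under which the ketone is already in place and the phenols are protonated as they are released, to give 20.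

**Step 4.** The coupling site lies between a free hydroxyl and a triisopropylsilyloxy group, so transmetalation may be slow and protodeiodination may compete. Aqueous base may also strip an aryl silyl ether. The fallback makes the same bond by a Heck reaction and rejoins at 7; it sets out from 3 and 5. Pd(OAc)2, Bu4NCl and Et3N in DMF at 80 °C should give 1-{2-hydroxy-3-[(E)-3-methyl-3-(triethylsilyloxy)but-1-en-1-yl]-4,6-bis(triisopropylsilyloxy)phenyl}ethan-1-one F8. The carbinol carbon has no hydrogen, so only the styrene can form. Hydrogenation of F8 (H2, Pd/C, EtOAc) should then give 7.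

## Further compounds

F1 | step 13 | (E)-3-(dimethylamino)-1-{2-hydroxy-3-[3-methyl-3-(triethylsilyloxy)butyl]-4,6-bis(triisopropylsilyloxy)phenyl}prop-2-en-1-one | CN(C)/C=C/C(=O)c1c(O)c(CCC(C)(C)O[Si](CC)(CC)CC)c(O[Si](C(C)C)(C(C)C)C(C)C)cc1O[Si](C(C)C)(C(C)C)C(C)C
F2 | step 13 | 8-[3-methyl-3-(triethylsilyloxy)butyl]-5,7-bis(triisopropylsilyloxy)-4H-chromen-4-one | CC[Si](CC)(CC)OC(C)(C)CCc1c(O[Si](C(C)C)(C(C)C)C(C)C)cc(O[Si](C(C)C)(C(C)C)C(C)C)c2c1OC=CC2=O
F3 | step 13 | [2,2-dimethyl-7-(triisopropylsilyloxy)-2H-chromen-6-yl]boronic acid | OB(O)c1cc2c(cc1O[Si](C(C)C)(C(C)C)C(C)C)OC(C)(C)C=C2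
F4 | step 13 | (2S)-2-[2,2-dimethyl-7-(triisopropylsilyloxy)-2H-chromen-6-yl]-8-[3-methyl-3-(triethylsilyloxy)butyl]-5,7-bis(triisopropylsilyloxy)chroman-4-one | CC[Si](CC)(CC)OC(C)(C)CCc1c(O[Si](C(C)C)(C(C)C)C(C)C)cc(O[Si](C(C)C)(C(C)C)C(C)C)c2c1O[C@H](c1cc3c(cc1O[Si](C(C)C)(C(C)C)C(C)C)OC(C)(C)C=C3)CC2=O
F5 | step 11 | (E)-3-[2,2-dimethyl-7-(triisopropylsilyloxy)-2H-chromen-6-yl]prop-2-en-1-yl 1H-imidazole-1-carboxylate | O=C(OC/C=C/c1cc2c(cc1O[Si](C(C)C)(C(C)C)C(C)C)OC(C)(C)C=C2)n1ccnc1
F6 | step 11 | 2-acetyl-6-[3-methyl-3-(triethylsilyloxy)butyl]-3,5-bis(triisopropylsilyloxy)phenyl (E)-3-[2,2-dimethyl-7-(triisopropylsilyloxy)-2H-chromen-6-yl]prop-2-en-1-yl carbonate | CC(=O)c1c(OC(=O)OC/C=C/c2cc3c(cc2O[Si](C(C)C)(C(C)C)C(C)C)OC(C)(C)C=C3)c(CCC(C)(C)O[Si](CC)(CC)CC)c(O[Si](C(C)C)(C(C)C)C(C)C)cc1O[Si](C(C)C)(C(C)C)C(C)C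
F0 | step 12 | none | none
F7 | step 14 | (2S)-2-[2,2-dimethyl-7-(triisopropylsilyloxy)-2H-chromen-6-yl]-8-(3-hydroxy-3-methylbutyl)-5,7-bis(triisopropylsilyloxy)chroman-4-one | CC(C)(O)CCc1c(O[Si](C(C)C)(C(C)C)C(C)C)cc(O[Si](C(C)C)(C(C)C)C(C)C)c2c1O[C@H](c1cc3c(cc1O[Si](C(C)C)(C(C)C)C(C)C)OC(C)(C)C=C3)CC2=O
F8 | step 4 | 1-{2-hydroxy-3-[(E)-3-methyl-3-(triethylsilyloxy)but-1-en-1-yl]-4,6-bis(triisopropylsilyloxy)phenyl}ethan-1-one | CC(=O)c1c(O)c(/C=C/C(C)(C)O[Si](CC)(CC)CC)c(O[Si](C(C)C)(C(C)C)C(C)C)cc1O[Si](C(C)C)(C(C)C)C(C)C
A1 | alternative 1 | (2S)-2-[7-(tert-butyldimethylsilyloxy)-2,2-dimethyl-2H-chromen-6-yl]-5,7-dihydroxy-8-[3-methyl-3-(triethylsilyloxy)butyl]chroman-4-one | CC(C)(O[Si](CC)(CC)CC)CCc1c(O)cc(O)c2c1O[C@H](c1cc3c(cc1O[Si](C)(C)C(C)(C)C)OC(C)(C)C=C3)CC2=O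
A2 | alternative 1 | (2S)-2-[7-(tert-butyldimethylsilyloxy)-2,2-dimethyl-2H-chromen-6-yl]-6-[1-(2,2-dimethyl-4-oxo-4H-1,3-dioxin-6-yl)-4-methyl-4-(triethylsilyloxy)pentyl]-2,3-dihydro-4H-pyran-4-one | CC(C)(O[Si](CC)(CC)CC)CCC(C1=CC(=O)OC(C)(C)O1)C1=CC(=O)C[C@@H](c2cc3c(cc2O[Si](C)(C)C(C)(C)C)OC(C)(C)C=C3)O1
A3 | alternative 1 | acylketene from A2: (2S)-2-[7-(tert-butyldimethylsilyloxy)-2,2-dimethyl-2H-chromen-6-yl]-6-[6-methyl-1,3-dioxo-6-(triethylsilyloxy)hept-1-en-4-yl]-2,3-dihydro-4H-pyran-4-one | CC(C)(O[Si](CC)(CC)CC)CCC(C(=O)C=C=O)C1=CC(=O)C[C@@H](c2cc3c(cc2O[Si](C)(C)C(C)(C)C)OC(C)(C)C=C3)O1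
A4 | alternative 2 | (2S,4S)-2-(7-hydroxy-2,2-dimethyl-2H-chromen-6-yl)-8-(3-hydroxy-3-methylbutyl)-4-methoxy-5,7-bis(methoxymethoxy)chromane | CC(C)(O)CCc1c(OCOC)cc(OCOC)c2c1O[C@H](c1cc3c(cc1O)OC(C)(C)C=C3)C[C@@H]2OC
A5 | alternative 2 | 2-(dimethoxymethyl)-6-(3-hydroxy-3-methylbutyl)-3,5-bis(methoxymethoxy)phenol | CC(C)(O)CCc1c(OCOC)cc(OCOC)c(C(OC)OC)c1O
A6 | alternative 2 | 6-ethenyl-2,2-dimethyl-2H-chromen-7-ol | C=Cc1cc2c(cc1O)OC(C)(C)C=C2
A7 | alternative 2 | 2-(3-hydroxy-3-methylbutyl)-6-(methoxymethylidene)-3,5-bis(methoxymethoxy)cyclohexa-2,4-dien-1-one | COC=C1C(=O)C(CCC(C)(C)O)=C(OCOC)C=C1OCOC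
A8 | alternative 3 | (2S)-2-[2,2-dimethyl-7-(triisopropylsilyloxy)-2H-chromen-6-yl]-5,7-bis(methoxymethoxy)-8-[3-methyl-3-(triethylsilyloxy)butyl]chroman-4-one | CC(C)(O[Si](CC)(CC)CC)CCc1c(OCOC)cc(OCOC)c2c1O[C@H](c1cc3c(cc1O[Si](C(C)C)(C(C)C)C(C)C)OC(C)(C)C=C3)CC2=O
A9 | alternative 3 | (2S)-5,7-bis(methoxymethoxy)-2-[4-(2-methylbut-3-yn-2-yloxy)-2-(triisopropylsilyloxy)phenyl]-8-[3-methyl-3-(triethylsilyloxy)butyl]chroman-4-one | CC(C)(O[Si](CC)(CC)CC)CCc1c(OCOC)cc(OCOC)c2c1O[C@H](c1ccc(OC(C)(C)C#C)cc1O[Si](C(C)C)(C(C)C)C(C)C)CC2=O
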